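**Strategy.** Everything rests on disconnecting the side chain between carbinol carbon C6' and methylene C7' (chain numbered C1'–C11' outward from the lactone ring). The array C6'(OH)–C7'H2–C8'(CH3)=C9'H is the retron of an allylboration with allylic transposition. An enantioenriched α-substituted β-methallyl boronic ester, whose alkene still sits as an isopropenyl group beside a boron-bearing stereocentre, attacks an (R,R)-epoxy enal through its terminal CH2. One operation joins the furan and lactone halves, shifts the alkene into the E-trisubstituted C8'=C9' position and trades the boron-bearing stereocentre for C6'. The hydroxy-γ-lactone is unmasked last by invertive 5-exo opening of the epoxide by the carboxyl group.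

Key step: step 10

Remark: epoxide 11 and alcohol 12 are used as racemates because their stereocentre is erased in step 6; (+)-sparteine and the D-fructose-derived Shi ketone are taken as purchased reagents.

Step 1
Reactants: 1 3-bromofuran; 2 oxetane
Product: 4 3-(furan-3-yl)propan-1-ol, via furan-3-yllithium 3 (not isolated)
Conditions: n-BuLi, THF, –78 °C; then 2, BF3·OEt2, –78 °C; aq. NaHCO3
Reagents that add atoms: n-butyllithium, [Li]CCCC (supplies only the lithium held in 3)
Why: Bromine–lithium exchange at –78 °C keeps the 3-lithio regiochemistry, and the aryllithium should open the BF3-activated oxetane by SN2 ring opening to give the three-carbon alcohol.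

Step 2
Reactants: 4 3-(furan-3-yl)propan-1-ol
Product: 5 3-(furan-3-yl)propyl N,N-diisopropylcarbamate
Conditions: iPr2NCOCl, Et3N, CH2Cl2, reflux
Reagents that add atoms: N,N-diisopropylcarbamoyl chloride, CC(C)N(C(C)C)C(Cl)=O
Why: O-carbamoylation of the primary alcohol installs the group that directs and stabilises the α-lithiation of the next step.

Step 3
Reactants: 5 3-(furan-3-yl)propyl N,N-diisopropylcarbamate; 6 isopropenylboronic acid pinacol ester
Product: 9 2-[(3S)-5-(furan-3-yl)-2-methylpent-1-en-3-yl]-4,4,5,5-tetramethyl-1,3,2-dioxaborolane, via lithiated carbamate 7 (not isolated), via boronate complex 8 (not isolated)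
Conditions: s-BuLi, (+)-sparteine, Et2O, –78 °C; then 6, –78 °C; then warm to reflux
Reagents that add atoms: sec-butyllithium, [Li]C(C)CC (supplies only the lithium held in 7 and 8)
Why: Lithiation–borylation, in which (+)-sparteine-mediated removal of the pro-R α-proton, stereoretentive capture by boron and stereoinvertive 1,2-migration of the isopropenyl group with loss of the carbamate should set the boron-bearing stereocentre as S.

Step 4
Reactants: 10 geranyl acetate
Product: 11 (2E)-5-(3,3-dimethyloxiran-2-yl)-3-methylpent-2-en-1-yl acetate (racemic)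
Conditions: mCPBA, NaHCO3, CH2Cl2, 0 °C
Reagents that add atoms: 3-chloroperoxybenzoic acid, O=C(OO)c1cccc(Cl)c1
Why: Prilezhaev epoxidation should take the electron-rich 6,7-alkene because the 2,3-alkene is deactivated by the allylic acetate.

Step 5
Reactants: 11 (2E)-5-(3,3-dimethyloxiran-2-yl)-3-methylpent-2-en-1-yl acetate
Product: 12 (2E)-6-hydroxy-3,7-dimethylocta-2,7-dien-1-yl acetate (racemic)
Conditions: Al(OiPr)3, toluene, 110 °C; aq. work-up
Reagents that add atoms: none
Why: Aluminium-alkoxide-promoted isomerisation of an epoxide to an allylic alcohol, in which a syn-elimination through a six-membered transition state takes a methyl proton and breaks the tertiary C–O bond to leave the secondary alcohol beside an isopropenyl group.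

Step 6
Reactants: 12 (2E)-6-hydroxy-3,7-dimethylocta-2,7-dien-1-yl acetate; 13 trimethyl orthoacetate
Product: 15 methyl (4E,8E)-10-acetoxy-4,8-dimethyldeca-4,8-dienoate, via ketene acetal 14 (not isolated)
Conditions: 13 (excess), EtCO2H (cat.), 110 to 140 °C, MeOH distilled off
Reagents that add atoms: none
Why: Johnson–Claisen rearrangement, whose chair transition state with the carbinol substituent pseudo-equatorial should give the E-trisubstituted 4-methyl-4-enoate and erase the carbinol stereocentre.

Step 7
Reactants: 15 methyl (4E,8E)-10-acetoxy-4,8-dimethyldeca-4,8-dienoate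
Product: 16 methyl 3-[(2R,3R)-3-[(3E)-5-acetoxy-3-methylpent-3-en-1-yl]-2-methyloxiran-2-yl]propanoate
Conditions: D-fructose-derived Shi ketone (1,2:4,5-di-O-isopropylidene-β-D-erythro-2,3-hexodiulo-2,6-pyranose, cat.), KHSO5 (Oxone), K2CO3, Bu4NHSO4, MeCN/CH2(OMe)2/aq. Na2B4O7 buffer, 0 °C
Reagents that add atoms: potassium peroxymonosulfate, [K+].[O-]S(=O)(=O)OO
Why: Shi epoxidation, in which the chiral dioxirane should attack the E-trisubstituted 4,5-alkene through the spiro transition state to give the (R,R)-epoxide, while the alkene next to the allylic acetate is too electron-poor to compete.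

Step 8
Reactants: 16 methyl 3-[(2R,3R)-3-[(3E)-5-acetoxy-3-methylpent-3-en-1-yl]-2-methyloxiran-2-yl]propanoate
Product: 17 methyl 3-[(2R,3R)-3-[(3E)-5-hydroxy-3-methylpent-3-en-1-yl]-2-methyloxiran-2-yl]propanoate
Conditions: K2CO3, MeOH, 0 °C
Reagents that add atoms: none
Why: Base-catalysed transesterification should remove the acetate; exchange at the methyl ester is degenerate in methanol and the trisubstituted epoxide is inert to methoxide.

Step 9
Reactants: 17 methyl 3-[(2R,3R)-3-[(3E)-5-hydroxy-3-methylpent-3-en-1-yl]-2-methyloxiran-2-yl]propanoate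
Product: 18 methyl 3-[(2R,3R)-2-methyl-3-[(3E)-3-methyl-5-oxopent-3-en-1-yl]oxiran-2-yl]propanoate
Conditions: MnO2, CH2Cl2, rt
Reagents that add atoms: none
Why: Chemoselective MnO2 oxidation of the allylic alcohol should give the E-enal without touching the epoxide or the ester.

Step 10
Reactants: 9 2-[(3S)-5-(furan-3-yl)-2-methylpent-1-en-3-yl]-4,4,5,5-tetramethyl-1,3,2-dioxaborolane; 18 methyl 3-[(2R,3R)-2-methyl-3-[(3E)-3-methyl-5-oxopent-3-en-1-yl]oxiran-2-yl]propanoate
Product: 22 methyl 3-[(2R,3R)-3-[(3E,5R,7E)-10-(furan-3-yl)-5-hydroxy-3,7-dimethyldeca-3,7-dien-1-yl]-2-methyloxiran-2-yl]propanoate, via lithium butylboronate complex 19 (not isolated), via allyl borinic ester 20 (not isolated), via borinate adduct 21 (not isolated)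
Conditions: 9, n-BuLi, THF, –78 °C; (CF3CO)2O, –78 °C; then 18, –78 °C to rt; aq. NaHCO3
Reagents that add atoms: n-butyllithium, [Li]CCCC (butyl and lithium held only in 19 to 21); trifluoroacetic anhydride, O=C(OC(=O)C(F)(F)F)C(F)(F)F (trifluoroacetyl held only in 20 and 21)
Why: n-BuLi adds to boron of 9 and trifluoroacetic anhydride acylates one pinacol oxygen of complex 19, so that the ring-opened B-butyl borinic ester 20 exists before the aldehyde arrives; 20 then binds the carbonyl oxygen of 18 and transfers the allyl group through a closed six-membered chair (Zimmerman–Traxler type, SE2'), forming the C6'–C7' bond from the terminal CH2 of 9 while the alkene shifts to C8'=C9'. The closest known reaction is the borinic-ester variant of the allylboration of aldehydes with α-substituted β-methallyl pinacol boronic esters. No ring is closed; the only ring is the transient chair. The new stereocentre C6' is controlled solely by the boron-bearing stereocentre of 9 (1,3-chirality transfer: with the furylethyl group pseudo-equatorial and the alkenyl residue of the aldehyde equatorial, the S-boronate should give 6'R), the remote epoxide centres of 18 having no influence. The step needs E over Z selectivity, which also decides the C6' configuration because the Z-chair attacks the opposite aldehyde face; it is secured by the borinic ester, whose single alkoxy ligand removes the clash with the pinacol methyl groups that forces the α-substituent axial in the parent pinacol ester. It also needs 1,2- over 1,4-addition and aldehyde over ester or epoxide, which the closed transition state and the low temperature should secure.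

Step 11
Reactants: 22 methyl 3-[(2R,3R)-3-[(3E,5R,7E)-10-(furan-3-yl)-5-hydroxy-3,7-dimethyldeca-3,7-dien-1-yl]-2-methyloxiran-2-yl]propanoate
Product: 25 (5S)-5-[(1R,4E,6R,8E)-11-(furan-3-yl)-1,6-dihydroxy-4,8-dimethylundeca-4,8-dien-1-yl]-5-methyloxolan-2-one, via lithium epoxy carboxylate 23 (not isolated), via epoxy acid 24 (not isolated)
Conditions: LiOH, THF/H2O, 0 °C to rt; then 1 M HCl to pH 3–4, EtOAc; pyridinium p-toluenesulfonate (cat.), CH2Cl2, rt
Reagents that add atoms: lithium hydroxide, [Li+].[OH-] (its oxygen replaces the methoxy oxygen; lithium held only in 23)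
Why: Saponification followed by acid-mediated epoxy-acid lactonisation, in which the carboxyl oxygen should open the epoxide at the tertiary carbon (5-exo, inversion, giving 5S) while the secondary C–O bond is untouched (1'R), under conditions mild enough for the furan and the allylic alcohol.

**Compound list**

1 | 3-bromofuran | Brc1ccoc1 | starting material
2 | oxetane | C1COC1 | starting material
3 | furan-3-yllithium | [Li]c1ccoc1 | intermediate
4 | 3-(furan-3-yl)propan-1-ol | OCCCc1ccoc1 | intermediate
5 | 3-(furan-3-yl)propyl N,N-diisopropylcarbamate | CC(C)N(C(C)C)C(=O)OCCCc1ccoc1 | intermediate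
6 | isopropenylboronic acid pinacol ester (4,4,5,5-tetramethyl-2-(prop-1-en-2-yl)-1,3,2-dioxaborolane) | CC(=C)B1OC(C)(C)C(C)(C)O1 | starting material
7 | (1R)-3-(furan-3-yl)-1-lithiopropyl N,N-diisopropylcarbamate (sparteine complex) | CC(C)N(C(C)C)C(=O)O[C@H]([Li])CCc1ccoc1 | intermediate
8 | lithium boronate complex of 7 and 6 (R at carbon, isopropenyl on boron) | CC(C)N(C(C)C)C(=O)O[C@@H](CCc1ccoc1)[B-]1(C(C)=C)OC(C)(C)C(C)(C)O1.[Li+] | intermediate
9 | 2-[(3S)-5-(furan-3-yl)-2-methylpent-1-en-3-yl]-4,4,5,5-tetramethyl-1,3,2-dioxaborolane | C=C(C)[C@H](CCc1ccoc1)B1OC(C)(C)C(C)(C)O1 | intermediate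
10 | geranyl acetate ((2E)-3,7-dimethylocta-2,6-dien-1-yl acetate) | CC(C)=CCC/C(C)=C/COC(C)=O | starting material
11 | (2E)-5-(3,3-dimethyloxiran-2-yl)-3-methylpent-2-en-1-yl acetate (racemic) | CC1(C)OC1CC/C(C)=C/COC(C)=O | intermediate
12 | (2E)-6-hydroxy-3,7-dimethylocta-2,7-dien-1-yl acetate (racemic) | C=C(C)C(O)CC/C(C)=C/COC(C)=O | intermediate
13 | trimethyl orthoacetate | CC(OC)(OC)OC | starting material
14 | mixed ketene acetal of 12 (1-methoxyvinyl ether) | C=C(OC)OC(CC/C(C)=C/COC(C)=O)C(C)=C | intermediate
15 | methyl (4E,8E)-10-acetoxy-4,8-dimethyldeca-4,8-dienoate | COC(=O)CC/C(C)=C/CC/C(C)=C/COC(C)=O | intermediate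
16 | methyl 3-[(2R,3R)-3-[(3E)-5-acetoxy-3-methylpent-3-en-1-yl]-2-methyloxiran-2-yl]propanoate | COC(=O)CC[C@@]1(C)O[C@@H]1CC/C(C)=C/COC(C)=O | intermediate
17 | methyl 3-[(2R,3R)-3-[(3E)-5-hydroxy-3-methylpent-3-en-1-yl]-2-methyloxiran-2-yl]propanoate | COC(=O)CC[C@@]1(C)O[C@@H]1CC/C(C)=C/CO | intermediate
18 | methyl 3-[(2R,3R)-2-methyl-3-[(3E)-3-methyl-5-oxopent-3-en-1-yl]oxiran-2-yl]propanoate | COC(=O)CC[C@@]1(C)O[C@@H]1CC/C(C)=C/C=O | intermediate
19 | lithium B-butyl boronate complex of 9 | CCCC[B-]1([C@@H](CCc2ccoc2)C(C)=C)OC(C)(C)C(C)(C)O1.[Li+] | intermediate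
20 | 2,3-dimethyl-3-(trifluoroacetoxy)butan-2-yl butyl[(3S)-5-(furan-3-yl)-2-methylpent-1-en-3-yl]borinate | CCCCB([C@@H](CCc1ccoc1)C(C)=C)OC(C)(C)C(C)(C)OC(=O)C(F)(F)F | intermediate
21 | O-borinate of 22 (butyl, 2,3-dimethyl-3-(trifluoroacetoxy)butan-2-yloxy on boron) | C/C(=C\[C@H](OB(CCCC)OC(C)(C)C(C)(C)OC(=O)C(F)(F)F)C/C(C)=C/CCc1ccoc1)CC[C@H]1O[C@]1(C)CCC(=O)OC | intermediate
22 | methyl 3-[(2R,3R)-3-[(3E,5R,7E)-10-(furan-3-yl)-5-hydroxy-3,7-dimethyldeca-3,7-dien-1-yl]-2-methyloxiran-2-yl]propanoate | C/C(=C\[C@H](O)C/C(C)=C/CCc1ccoc1)CC[C@H]1O[C@]1(C)CCC(=O)OC | intermediate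
23 | lithium 3-[(2R,3R)-3-[(3E,5R,7E)-10-(furan-3-yl)-5-hydroxy-3,7-dimethyldeca-3,7-dien-1-yl]-2-methyloxiran-2-yl]propanoate | C/C(=C\[C@H](O)C/C(C)=C/CCc1ccoc1)CC[C@H]1O[C@]1(C)CCC(=O)[O-].[Li+] | intermediate
24 | 3-[(2R,3R)-3-[(3E,5R,7E)-10-(furan-3-yl)-5-hydroxy-3,7-dimethyldeca-3,7-dien-1-yl]-2-methyloxiran-2-yl]propanoic acid | C/C(=C\[C@H](O)C/C(C)=C/CCc1ccoc1)CC[C@H]1O[C@]1(C)CCC(=O)O | intermediate
25 | (5S)-5-[(1R,4E,6R,8E)-11-(furan-3-yl)-1,6-dihydroxy-4,8-dimethylundeca-4,8-dien-1-yl]-5-methyloxolan-2-one | C/C(=C\[C@H](O)C/C(C)=C/CCc1ccoc1)CC[C@@H](O)[C@]1(C)CCC(=O)O1 | target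

**Totals.** Total step count: 11. Longest linear sequence: 8 steps (steps 4 to 11, from geranyl acetate 10 to 25); the boronate branch (steps 1 to 3) joins at step 10.

**Steps most likely to fail**

Step 10. The chair transition state may lose control: if the α-substituent slips into the pseudo-axial position, the Z-alkene forms together with the wrong configuration at C6'. The Lewis-acidic boron species may also open the epoxide. The fallback makes the same C6'–C7' bond without stereocontrol by an α-selective allylbarium addition and then sets the carbinol by oxidation and Corey–Bakshi–Shibata reduction. It sets out from 9 and 18. Oxidation of 9 (NaBO3, THF/H2O) should give (3S)-5-(furan-3-yl)-2-methylpent-1-en-3-ol F1. SOCl2 in Et2O should convert it with allylic transposition into 3-[(3E)-5-chloro-4-methylpent-3-en-1-yl]furan F2. The allylbarium reagent made from F2 (activated barium from BaI2 and lithium biphenylide, THF, –78 °C) should add to 18 through its α-carbon with retention of the E-geometry, giving methyl 3-[(2R,3R)-3-[(3E,7E)-10-(furan-3-yl)-5-hydroxy-3,7-dimethyldeca-3,7-dien-1-yl]-2-methyloxiran-2-yl]propanoate as both C5 epimers F3. MnO2 in CH2Cl2 should give methyl 3-[(2R,3R)-3-[(3E,7E)-10-(furan-3-yl)-3,7-dimethyl-5-oxodeca-3,7-dien-1-yl]-2-methyloxiran-2-yl]propanoate F4. Reduction of F4 with catecholborane and the (S)-2-methyl-CBS-oxazaborolidine ((S)-1-methyl-3,3-diphenyltetrahydro-1H,3H-pyrrolo[1,2-c][1,3,2]oxazaborole), the alkenyl group acting as the large substituent, should give the 5R alcohol, where the fallback comes back to the route at 22.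

Step 3. During the slow α-lithiation, sec-butyllithium may instead deprotonate the furan ring at C2 or C5, or the 1,2-migration of the boronate complex may stay incomplete. The fallback is a copper-catalysed enantioselective SN2' borylation of an allylic carbonate, which needs no organolithium. It sets out from 4. Dess–Martin oxidation should give 3-(furan-3-yl)propanal F5. Wittig reaction with Ph3P=C(CH3)CO2Et (toluene, 80 °C) should give ethyl (2E)-5-(furan-3-yl)-2-methylpent-2-enoate F6. Reduction with iBu2AlH (CH2Cl2, –78 °C) should give (2E)-5-(furan-3-yl)-2-methylpent-2-en-1-ol F7. ClCO2Me and pyridine should give (2E)-5-(furan-3-yl)-2-methylpent-2-en-1-yl methyl carbonate F8. B2pin2, CuCl, KOtBu and a chiral bisphosphine such as 2,3-bis(tert-butylmethylphosphino)quinoxaline (the enantiomer that leads to the S product) should deliver boron to the γ-carbon with loss of the carbonate, and the fallback comes back to the route at 9.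

Step 5. At 110 °C the acetyl group may be transferred to the aluminium alkoxide (transesterification), leaving diol or scrambled acetates. The fallback is a Schenck ene reaction, which is inert toward the ester. It sets out from 10. Photooxygenation (O2, hν, tetraphenylporphyrin, CH2Cl2, 0 °C) should give (2E)-6-hydroperoxy-3,7-dimethylocta-2,7-dien-1-yl acetate F9 together with its tertiary regioisomer, which is removed by chromatography after reduction. PPh3 should reduce F9, and the fallback comes back to the route at 12.

**Further compounds**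

F1 | step 10 | (3S)-5-(furan-3-yl)-2-methylpent-1-en-3-ol | C=C(C)[C@@H](O)CCc1ccoc1
F2 | step 10 | 3-[(3E)-5-chloro-4-methylpent-3-en-1-yl]furan | ClC/C(C)=C/CCc1ccoc1
F3 | step 10 | methyl 3-[(2R,3R)-3-[(3E,7E)-10-(furan-3-yl)-5-hydroxy-3,7-dimethyldeca-3,7-dien-1-yl]-2-methyloxiran-2-yl]propanoate (both C5 epimers) | C/C(=C\C(O)C/C(C)=C/CCc1ccoc1)CC[C@H]1O[C@]1(C)CCC(=O)OC
F4 | step 10 | methyl 3-[(2R,3R)-3-[(3E,7E)-10-(furan-3-yl)-3,7-dimethyl-5-oxodeca-3,7-dien-1-yl]-2-methyloxiran-2-yl]propanoate | C/C(=C\C(=O)C/C(C)=C/CCc1ccoc1)CC[C@H]1O[C@]1(C)CCC(=O)OC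
F5 | step 3 | 3-(furan-3-yl)propanal | O=CCCc1ccoc1
F6 | step 3 | ethyl (2E)-5-(furan-3-yl)-2-methylpent-2-enoate | CCOC(=O)/C(C)=C/CCc1ccoc1
F7 | step 3 | (2E)-5-(furan-3-yl)-2-methylpent-2-en-1-ol | OC/C(C)=C/CCc1ccoc1
F8 | step 3 | (2E)-5-(furan-3-yl)-2-methylpent-2-en-1-yl methyl carbonate | COC(=O)OC/C(C)=C/CCc1ccoc1
F9 | step 5 | (2E)-6-hydroperoxy-3,7-dimethylocta-2,7-dien-1-yl acetate (racemic) | C=C(C)C(OO)CC/C(C)=C/COC(C)=O
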